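**Plan**

1. Retrosynthesis: the enone Cα=Cβ bond is cut first (aldol condensation of a ring A acetophenone with a ring B aldehyde), then the ring A C1'–acetyl bond, then the C=CH2 and C–CH3 bonds of the isopropenyl group (back to an aldehyde carbon), and last the bond between the benzylic CH2 on C3' and the stereocentre.
2. Enabling feature: that benzylic CH2 sits on ring A C3', ortho to the C2' hydroxyl, so it can be the exocyclic methylene of an ortho-quinone methide; the adjacent stereocentre is the α-carbon of 5-methylhex-4-enal, whose carbonyl carbon later becomes the isopropenyl carbon.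
3. Forward: a bis(MOM) phloroglucinol sulfone and the aldehyde are joined by aminocatalysis to a 3-prenylchroman-2-ol (the only ring made, reopened by MeMgBr). Protection, oxidation and methylenation finish the lavandulyl chain; ortho-lithiation acetylates ring A; Claisen–Schmidt condensation and MOM removal give the chalcone.
4. Stereochemistry: the single (R) centre comes from the (S)-pyrrolidine catalyst in the key step and is afterwards exposed only to non-basic carbonyl chemistry while α to a carbonyl; the E enone comes from the aldol dehydration.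

Key step: step 5

Assumption: the (S) catalyst is taken to give the 3R lactol, following its usual sense of induction (electrophile on the enamine face remote from the diphenyl(silyloxy)methyl group); the mirror-image catalyst would be used if the opposite sense were found.

**Route**

Step 1
Reactants: 1 2,4,6-trihydroxybenzaldehyde
Product: 2 2-hydroxy-4,6-bis(methoxymethoxy)benzaldehyde
Conditions: MOMCl (2.2 equiv), iPr2NEt, CH2Cl2, 0 °C to rt
Reagents that add atoms: chloromethyl methyl ether (MOMCl), COCCl
Why: Williamson-type O-alkylation should take the 4-hydroxyl and one ortho hydroxyl, while the last ortho hydroxyl stays free because its hydrogen bond to the formyl oxygen lowers its nucleophilicity.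

Step 2
Reactants: 2 2-hydroxy-4,6-bis(methoxymethoxy)benzaldehyde
Product: 3 2-(hydroxymethyl)-3,5-bis(methoxymethoxy)phenol
Conditions: NaBH4, THF–MeOH, 0 °C; pH 7 phosphate buffer
Reagents that add atoms: none
Why: Borohydride reduction of the aldehyde should stop at the salicyl alcohol when run cold and quenched at neutral pH, and the crude alcohol is used at once because it ionises easily.

Step 3
Reactants: 3 2-(hydroxymethyl)-3,5-bis(methoxymethoxy)phenol; 4 sodium 4-methylbenzenesulfinate
Product: 5 3,5-bis(methoxymethoxy)-2-[(4-methylbenzenesulfonyl)methyl]phenol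
Conditions: 4 (3 equiv), AcOH, THF–H2O, 0 °C to rt
Reagents that add atoms: none
Why: The trioxygenated benzylic alcohol ionises under weak acid and the soft sulfinate captures the cation at sulfur (SN1-type benzylic substitution), the excess of sulfinate being meant to outcompete C-alkylation of the ring, while MOM ethers tolerate acetic acid.

Step 4
Reactants: 6 2-methylbut-3-en-2-ol; 7 ethyl vinyl ether
Product: 9 5-methylhex-4-enal, via allyl vinyl ether 8 (not isolated)
Conditions: 7 (excess), H3PO4 (cat.), sealed vessel, 130 °C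
Reagents that add atoms: none
Why: Acid-catalysed vinyl transfer with loss of ethanol gives the tertiary allyl vinyl ether 8, which undergoes Claisen rearrangement at this temperature to the γ,δ-unsaturated aldehyde, the dimethyl-substituted alkene having no geometry to control.

Step 5
Reactants: 5 3,5-bis(methoxymethoxy)-2-[(4-methylbenzenesulfonyl)methyl]phenol; 9 5-methylhex-4-enal
Product: 13 (3R)-5,7-bis(methoxymethoxy)-3-(3-methylbut-2-en-1-yl)chroman-2-ol (anomeric mixture), via enamine 10 (not isolated), via quinone methide 11 (not isolated), via hydroxy aldehyde 12 (not isolated)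
Conditions: (S)-2-[diphenyl(trimethylsilyloxy)methyl]pyrrolidine (20 mol %), K2CO3 (1.5 equiv), 9 (3 equiv), CH2Cl2, 0 °C to rt
Reagents that add atoms: none
Why: K2CO3 deprotonates the phenol of 5 and the phenoxide expels sulfinate to give quinone methide 11, while the pyrrolidine condenses with 9 to the E enamine 10, whose α-carbon adds to the exocyclic methylene of 11 with rearomatisation; hydrolytic release of the catalyst gives hydroxy aldehyde 12, which closes to the lactol. The closest known reaction type is the aminocatalytic α-(2-hydroxybenzyl)ation of aldehydes by ortho-quinone methides set free with base from 2-(sulfonylmethyl)phenols, a formal [4+2] annulation to chroman-2-ols. The pyran ring closes by 6-exo-trig addition of the phenol oxygen to the aldehyde carbonyl, and the anomeric centre is left as a mixture because step 6 removes it. The C3 stereocentre is set by the catalyst: its diphenyl(trimethylsilyloxy)methyl group blocks one face of the s-trans E enamine, so the methylene adds to the open face, which for the (S) catalyst should give 3R. Only the enamine face needs control (the methide CH2 does not become a stereocentre), together with chemoselectivity for enamine capture over self-condensation of the electron-rich ring, which slow release of 11 by the heterogeneous base and the excess of 9 are meant to secure. Lactol formation also removes the aldehyde from the amine, which should protect the new α-stereocentre from epimerisation.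

Step 6
Reactants: 13 (3R)-5,7-bis(methoxymethoxy)-3-(3-methylbut-2-en-1-yl)chroman-2-ol
Product: 15 (3R)-3-{[2-hydroxy-4,6-bis(methoxymethoxy)phenyl]methyl}-6-methylhept-5-en-2-ol (both C2 epimers), via magnesium phenoxide aldehyde 14 (not isolated)
Conditions: MeMgBr (4 equiv), THF, 0 °C to rt; aq. NH4Cl
Reagents that add atoms: methylmagnesium bromide, C[Mg]Br
Why: MeMgBr first deprotonates the lactol, whose magnesium alkoxide opens to the ring-opened aldehyde as its magnesium phenoxide 14, and Grignard 1,2-addition to that aldehyde should be faster than enolisation, so C3 is carried through unchanged while the new carbinol centre forms as a mixture that step 8 removes.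

Step 7
Reactants: 15 (3R)-3-{[2-hydroxy-4,6-bis(methoxymethoxy)phenyl]methyl}-6-methylhept-5-en-2-ol
Product: 16 (3R)-6-methyl-3-{[2,4,6-tris(methoxymethoxy)phenyl]methyl}hept-5-en-2-ol (both C2 epimers)
Conditions: MOMCl (1.2 equiv), K2CO3, acetone, rt
Reagents that add atoms: chloromethyl methyl ether (MOMCl), COCCl
Why: Carbonate deprotonates only the phenol, so Williamson-type O-alkylation should protect it selectively and leave the secondary alcohol free for oxidation.

Step 8
Reactants: 16 (3R)-6-methyl-3-{[2,4,6-tris(methoxymethoxy)phenyl]methyl}hept-5-en-2-ol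
Product: 17 (3R)-6-methyl-3-{[2,4,6-tris(methoxymethoxy)phenyl]methyl}hept-5-en-2-one
Conditions: nPr4N[RuO4] (5 mol %), N-methylmorpholine N-oxide, 4 Å molecular sieves, CH2Cl2, rt
Reagents that add atoms: none
Why: Ley–Griffith oxidation converts both carbinol epimers to the one methyl ketone under neutral conditions that should neither epimerise the α-stereocentre nor touch the trisubstituted alkene or the MOM ethers.

Step 9
Reactants: 17 (3R)-6-methyl-3-{[2,4,6-tris(methoxymethoxy)phenyl]methyl}hept-5-en-2-one
Product: 18 1,3,5-tris(methoxymethoxy)-2-[(2R)-5-methyl-2-(prop-1-en-2-yl)hex-4-en-1-yl]benzene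
Conditions: Cp2Ti(μ-CH2)(μ-Cl)AlMe2, pyridine (cat.), THF–toluene, −40 to 0 °C
Reagents that add atoms: μ-chloro-μ-methylene-bis(cyclopentadienyl)titanium dimethylaluminium, Cp2Ti(μ-CH2)(μ-Cl)AlMe2, C[Al-]1(C)C[Ti](C2C=CC=C2)(C2C=CC=C2)[Cl+]1
Why: Tebbe olefination transfers CH2 to the ketone through the non-basic titanium methylidene, so the enolisable α-stereocentre should keep its configuration and the isopropenyl group of the lavandulyl chain is completed.

Step 10
Reactants: 18 1,3,5-tris(methoxymethoxy)-2-[(2R)-5-methyl-2-(prop-1-en-2-yl)hex-4-en-1-yl]benzene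
Product: 21 1-{2,4,6-tris(methoxymethoxy)-3-[(2R)-5-methyl-2-(prop-1-en-2-yl)hex-4-en-1-yl]phenyl}ethan-1-one, via aryllithium 19 (not isolated), via lithium hemiaminal 20 (not isolated)
Conditions: n-BuLi, THF, 0 °C; then MeC(O)N(OMe)Me, −78 °C to rt; aq. NH4Cl
Reagents that add atoms: N-methoxy-N-methylacetamide, CC(=O)N(C)OC
Why: Directed ortho-metalation removes one of the two ring protons, each flanked by two MOM ethers and interchangeable by rotation about the aryl–CH2 bond, and aryllithium 19 adds to the amide to give chelate 20, which releases the ketone only on work-up (Weinreb ketone synthesis), so a single regioisomer and no tertiary alcohol are expected.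

Step 11
Reactants: 22 2-hydroxy-4-methoxybenzaldehyde
Product: 23 4-methoxy-2-(methoxymethoxy)benzaldehyde
Conditions: MOMCl, K2CO3, acetone, reflux
Reagents that add atoms: chloromethyl methyl ether (MOMCl), COCCl
Why: Williamson-type O-alkylation of the phenoxide masks the ring B hydroxyl so that it cannot interfere with the base-mediated condensation.

Step 12
Reactants: 21 1-{2,4,6-tris(methoxymethoxy)-3-[(2R)-5-methyl-2-(prop-1-en-2-yl)hex-4-en-1-yl]phenyl}ethan-1-one; 23 4-methoxy-2-(methoxymethoxy)benzaldehyde
Product: 25 (2E)-3-[4-methoxy-2-(methoxymethoxy)phenyl]-1-{2,4,6-tris(methoxymethoxy)-3-[(2R)-5-methyl-2-(prop-1-en-2-yl)hex-4-en-1-yl]phenyl}prop-2-en-1-one, via aldol adduct 24 (not isolated)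
Conditions: KOH (aq.), EtOH, rt
Reagents that add atoms: none
Why: In this Claisen–Schmidt condensation the enolate of 21 adds to the non-enolisable aldehyde and aldol 24 dehydrates by E1cB to the conjugated E enone; with every phenol masked no flavanone can form, and the stereocentre, no longer α to a carbonyl, is inert to base.

Step 13
Reactants: 25 (2E)-3-[4-methoxy-2-(methoxymethoxy)phenyl]-1-{2,4,6-tris(methoxymethoxy)-3-[(2R)-5-methyl-2-(prop-1-en-2-yl)hex-4-en-1-yl]phenyl}prop-2-en-1-one
Product: 26 (2E)-3-(2-hydroxy-4-methoxyphenyl)-1-{2,4,6-trihydroxy-3-[(2R)-5-methyl-2-(prop-1-en-2-yl)hex-4-en-1-yl]phenyl}prop-2-en-1-one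
Conditions: 3 M HCl (aq.), MeOH, rt
Reagents that add atoms: none
Why: Acid-catalysed acetal exchange with methanol removes the four MOM groups as dimethoxymethane, and with dilute acid at room temperature this cleavage should outrun oxa-Michael closure to a flavanone and addition of a phenol to the isopropenyl group.

**Compound list**

1 | 2,4,6-trihydroxybenzaldehyde | O=Cc1c(O)cc(O)cc1O | starting material
2 | 2-hydroxy-4,6-bis(methoxymethoxy)benzaldehyde | O=Cc1c(O)cc(OCOC)cc1OCOC | intermediate
3 | 2-(hydroxymethyl)-3,5-bis(methoxymethoxy)phenol | OCc1c(O)cc(OCOC)cc1OCOC | intermediate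
4 | sodium 4-methylbenzenesulfinate | Cc1ccc(S(=O)[O-])cc1.[Na+] | starting material
5 | 3,5-bis(methoxymethoxy)-2-[(4-methylbenzenesulfonyl)methyl]phenol | Cc1ccc(S(=O)(=O)Cc2c(O)cc(OCOC)cc2OCOC)cc1 | intermediate
6 | 2-methylbut-3-en-2-ol | C=CC(C)(C)O | starting material
7 | ethyl vinyl ether | C=COCC | starting material
8 | 3-(ethenyloxy)-3-methylbut-1-ene | C=COC(C)(C)C=C | intermediate
9 | 5-methylhex-4-enal | CC(C)=CCCC=O | intermediate
10 | (2S)-2-[diphenyl(trimethylsilyloxy)methyl]-1-[(1E)-5-methylhexa-1,4-dien-1-yl]pyrrolidine | CC(C)=CC/C=C/N1CCC[C@H]1C(c1ccccc1)(c1ccccc1)O[Si](C)(C)C | intermediate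
11 | 3,5-bis(methoxymethoxy)-6-methylidenecyclohexa-2,4-dien-1-one | C=C1C(=O)C=C(OCOC)C=C1OCOC | intermediate
12 | (2R)-2-{[2-hydroxy-4,6-bis(methoxymethoxy)phenyl]methyl}-5-methylhex-4-enal | O=C[C@H](CC=C(C)C)Cc1c(O)cc(OCOC)cc1OCOC | intermediate
13 | (3R)-5,7-bis(methoxymethoxy)-3-(3-methylbut-2-en-1-yl)chroman-2-ol (anomeric mixture) | OC1Oc2cc(OCOC)cc(OCOC)c2C[C@H]1CC=C(C)C | intermediate
14 | bromomagnesium 2-[(2R)-2-formyl-5-methylhex-4-en-1-yl]-3,5-bis(methoxymethoxy)phenolate | O=C[C@H](CC=C(C)C)Cc1c(O[Mg]Br)cc(OCOC)cc1OCOC | intermediate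
15 | (3R)-3-{[2-hydroxy-4,6-bis(methoxymethoxy)phenyl]methyl}-6-methylhept-5-en-2-ol (both C2 epimers) | CC(O)[C@H](CC=C(C)C)Cc1c(O)cc(OCOC)cc1OCOC | intermediate
16 | (3R)-6-methyl-3-{[2,4,6-tris(methoxymethoxy)phenyl]methyl}hept-5-en-2-ol (both C2 epimers) | CC(O)[C@H](CC=C(C)C)Cc1c(OCOC)cc(OCOC)cc1OCOC | intermediate
17 | (3R)-6-methyl-3-{[2,4,6-tris(methoxymethoxy)phenyl]methyl}hept-5-en-2-one | CC(=O)[C@H](CC=C(C)C)Cc1c(OCOC)cc(OCOC)cc1OCOC | intermediate
18 | 1,3,5-tris(methoxymethoxy)-2-[(2R)-5-methyl-2-(prop-1-en-2-yl)hex-4-en-1-yl]benzene | C=C(C)[C@H](CC=C(C)C)Cc1c(OCOC)cc(OCOC)cc1OCOC | intermediate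
19 | {2,4,6-tris(methoxymethoxy)-3-[(2R)-5-methyl-2-(prop-1-en-2-yl)hex-4-en-1-yl]phenyl}lithium | C=C(C)[C@H](CC=C(C)C)Cc1c(OCOC)cc(OCOC)c([Li])c1OCOC | intermediate
20 | lithium 1-[methoxy(methyl)amino]-1-{2,4,6-tris(methoxymethoxy)-3-[(2R)-5-methyl-2-(prop-1-en-2-yl)hex-4-en-1-yl]phenyl}ethan-1-olate | C=C(C)[C@H](CC=C(C)C)Cc1c(OCOC)cc(OCOC)c(C(C)(O[Li])N(C)OC)c1OCOC | intermediate
21 | 1-{2,4,6-tris(methoxymethoxy)-3-[(2R)-5-methyl-2-(prop-1-en-2-yl)hex-4-en-1-yl]phenyl}ethan-1-one | C=C(C)[C@H](CC=C(C)C)Cc1c(OCOC)cc(OCOC)c(C(C)=O)c1OCOC | intermediate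
22 | 2-hydroxy-4-methoxybenzaldehyde | O=Cc1ccc(OC)cc1O | starting material
23 | 4-methoxy-2-(methoxymethoxy)benzaldehyde | O=Cc1ccc(OC)cc1OCOC | intermediate
24 | 3-hydroxy-3-[4-methoxy-2-(methoxymethoxy)phenyl]-1-{2,4,6-tris(methoxymethoxy)-3-[(2R)-5-methyl-2-(prop-1-en-2-yl)hex-4-en-1-yl]phenyl}propan-1-one | C=C(C)[C@H](CC=C(C)C)Cc1c(OCOC)cc(OCOC)c(C(=O)CC(O)c2ccc(OC)cc2OCOC)c1OCOC | intermediate
25 | (2E)-3-[4-methoxy-2-(methoxymethoxy)phenyl]-1-{2,4,6-tris(methoxymethoxy)-3-[(2R)-5-methyl-2-(prop-1-en-2-yl)hex-4-en-1-yl]phenyl}prop-2-en-1-one | C=C(C)[C@H](CC=C(C)C)Cc1c(OCOC)cc(OCOC)c(C(=O)/C=C/c2ccc(OC)cc2OCOC)c1OCOC | intermediate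
26 | (2E)-3-(2-hydroxy-4-methoxyphenyl)-1-{2,4,6-trihydroxy-3-[(2R)-5-methyl-2-(prop-1-en-2-yl)hex-4-en-1-yl]phenyl}prop-2-en-1-one | C=C(C)[C@H](CC=C(C)C)Cc1c(O)cc(O)c(C(=O)/C=C/c2ccc(OC)cc2O)c1O | target

**Step count**

Total: 13 steps. Longest linear sequence: 11 steps (steps 1, 2, 3, 5, 6, 7, 8, 9, 10, 12, 13).

**Steps most likely to fail**

Step 5. The quinone methide may be consumed by C-alkylation of the electron-rich phenoxide of 5 (oligomerisation) faster than the enamine captures it, or an uncatalysed base-mediated addition may erode the enantioselectivity. The fallback replaces catalyst control by auxiliary control; it sets out from 9 and 5 and comes back at 13. Aldehyde 9 would be oxidised with NaClO2/NaH2PO4/2-methylbut-2-ene (Pinnick oxidation) to 5-methylhex-4-enoic acid F1. Acid F1 would be N-acylated onto (S)-4-benzyloxazolidin-2-one (pivaloyl chloride, Et3N, LiCl, THF) to give (S)-4-benzyl-3-(5-methylhex-4-enoyl)oxazolidin-2-one F2. The lithium Z-enolate of F2 (LiN(SiMe3)2, THF, −78 °C) would be combined with the lithium phenoxide of 5 (a further equivalent of LiN(SiMe3)2) and the mixture allowed to reach 0 °C, so that the quinone methide is released in the presence of the enolate. Alkylation on the enolate face remote from the benzyl group should give (S)-4-benzyl-3-[(2R)-2-{[2-hydroxy-4,6-bis(methoxymethoxy)phenyl]methyl}-5-methylhex-4-enoyl]oxazolidin-2-one F3. On further warming, the phenoxide of F3 should attack the exocyclic imide carbonyl and expel the auxiliary, forming (3R)-5,7-bis(methoxymethoxy)-3-(3-methylbut-2-en-1-yl)chroman-2-one F4. Reduction of F4 with iBu2AlH (CH2Cl2, −78 °C) would return lactol 13.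

Step 3. Under acid the benzylic alcohol may ionise and alkylate another electron-rich ring instead of being trapped by sulfinate, and 3 itself may decompose before it is used. The fallback avoids both the free salicyl alcohol and the acid; it sets out from 2 and comes back at 5. Reductive amination of 2 with Me2NH and NaBH(OAc)3 (1,2-dichloroethane, rt) would give 2-[(dimethylamino)methyl]-3,5-bis(methoxymethoxy)phenol F5. N-Methylation of F5 with MeI in acetone would give 1-[2-hydroxy-4,6-bis(methoxymethoxy)phenyl]-N,N,N-trimethylmethanaminium iodide F6. Warming F6 with sulfinate 4 in DMF at 60 °C should expel trimethylamine and deliver sulfone 5 under neutral conditions.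

Step 13. Acid may close the 2'-hydroxyl onto the enone (flavanone formation), add a phenol to the protonated isopropenyl group (chroman formation) or cyclise the ring B hydroxyl onto the carbonyl (flavylium formation) while the last MOM groups are still being cleaved. The fallback avoids Brønsted acid by exchanging the acetals for silyl ethers; it sets out from 25 and comes back at 26. Treatment of 25 with Me3SiOTf and 2,2'-bipyridyl (CH2Cl2, 0 °C) should give (2E)-3-[4-methoxy-2-(trimethylsilyloxy)phenyl]-1-{3-[(2R)-5-methyl-2-(prop-1-en-2-yl)hex-4-en-1-yl]-2,4,6-tris(trimethylsilyloxy)phenyl}prop-2-en-1-one F7. The aryl silyl ethers of F7 would then be hydrolysed with water in THF at room temperature to give 26.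

**Further compounds**

F1 | step 5 | 5-methylhex-4-enoic acid | CC(C)=CCCC(=O)O
F2 | step 5 | (S)-4-benzyl-3-(5-methylhex-4-enoyl)oxazolidin-2-one | CC(C)=CCCC(=O)N1C(=O)OC[C@@H]1Cc1ccccc1
F3 | step 5 | (S)-4-benzyl-3-[(2R)-2-{[2-hydroxy-4,6-bis(methoxymethoxy)phenyl]methyl}-5-methylhex-4-enoyl]oxazolidin-2-one | O=C([C@H](CC=C(C)C)Cc1c(O)cc(OCOC)cc1OCOC)N1C(=O)OC[C@@H]1Cc1ccccc1
F4 | step 5 | (3R)-5,7-bis(methoxymethoxy)-3-(3-methylbut-2-en-1-yl)chroman-2-one | O=C1Oc2cc(OCOC)cc(OCOC)c2C[C@H]1CC=C(C)C
F5 | step 3 | 2-[(dimethylamino)methyl]-3,5-bis(methoxymethoxy)phenol | CN(C)Cc1c(O)cc(OCOC)cc1OCOC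
F6 | step 3 | 1-[2-hydroxy-4,6-bis(methoxymethoxy)phenyl]-N,N,N-trimethylmethanaminium iodide | C[N+](C)(C)Cc1c(O)cc(OCOC)cc1OCOC.[I-]
F7 | step 13 | (2E)-3-[4-methoxy-2-(trimethylsilyloxy)phenyl]-1-{3-[(2R)-5-methyl-2-(prop-1-en-2-yl)hex-4-en-1-yl]-2,4,6-tris(trimethylsilyloxy)phenyl}prop-2-en-1-one | C=C(C)[C@H](CC=C(C)C)Cc1c(O[Si](C)(C)C)cc(O[Si](C)(C)C)c(C(=O)/C=C/c2ccc(OC)cc2O[Si](C)(C)C)c1O[Si](C)(C)C
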